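## Retrosynthetic overview

- Last disconnection, and the only ring made: the C2–O1 bond of the dihydrofuran. The target is an isomer of an achiral 2-hydroxystilbene that already carries every carbon and both 4-hydroxybenzoate arms; an enantioselective Brønsted-acid hydroaryloxylation through a p-quinone methide closes it and sets C2 and C3 together.
- The aryl–alkene bond of that stilbene (C3–C3a of the target): Mizoroki–Heck union of coniferyl 4-hydroxybenzoate (ring A half) with its 5-iodo analogue (ring B half).
- Each cinnamyl ester arm: cross-metathesis of a 4-vinylphenol with allyl 4-hydroxybenzoate. The iodinated vinylphenol comes from 5-iodovanillin by Wittig methylenation.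
- Ring order: the four benzene rings are bought; the dihydrofuran ring is formed last; no protecting groups are used.
- Locants used below: C7 is the alkene carbon on ring A, C8 the alkene carbon bearing the CH2O arm; they become C2 and C3 of the dihydrobenzofuran.

Assumption: allyl 4-hydroxybenzoate is bought as a catalogue compound, and which enantiomer of the acid catalyst gives the (2S,3R) series must be found by experiment.

## Route

Step 1
Reactants: 1 2-methoxy-4-vinylphenol; 2 allyl 4-hydroxybenzoate
Product: 3 (E)-3-(4-hydroxy-3-methoxyphenyl)prop-2-en-1-yl 4-hydroxybenzoate (coniferyl 4-hydroxybenzoate)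
Conditions: second-generation Hoveyda–Grubbs catalyst RuCl2(H2IMes)(=CH-C6H4-2-OiPr) (3 mol%), 2 (3 equiv), CH2Cl2, 40 °C
Reagents that add atoms: none
Why: Olefin cross-metathesis of an electron-rich styrene with an excess of a terminal allyl ester is a well-behaved pairing for the phosphine-free ruthenium carbene, free phenols are tolerated, loss of ethylene drives it, and the conjugated disubstituted alkene forms as the E isomer under thermodynamic control; no stereocentre is formed.

Step 2
Reactants: 4 5-iodovanillin (4-hydroxy-3-iodo-5-methoxybenzaldehyde)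
Product: 5 2-iodo-6-methoxy-4-vinylphenol
Conditions: Ph3PCH3Br (2.5 equiv), KOtBu (2.4 equiv), THF, 0 °C to rt; aq. NH4Cl
Reagents that add atoms: methyltriphenylphosphonium bromide, C[P+](c1ccccc1)(c1ccccc1)c1ccccc1.[Br-]
Why: Wittig methylenation, in which the first equivalent of ylide is spent on the phenol and the phenoxide-deactivated aldehyde still reacts at room temperature as vanillin itself does, the aryl iodide is inert, and this only strongly basic step is placed before any base-labile cinnamyl ester exists; no stereocentre is formed.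

Step 3
Reactants: 5 2-iodo-6-methoxy-4-vinylphenol; 2 allyl 4-hydroxybenzoate
Product: 6 (E)-3-(4-hydroxy-3-iodo-5-methoxyphenyl)prop-2-en-1-yl 4-hydroxybenzoate (5-iodoconiferyl 4-hydroxybenzoate)
Conditions: second-generation Hoveyda–Grubbs catalyst RuCl2(H2IMes)(=CH-C6H4-2-OiPr) (5 mol%), 2 (3 equiv), CH2Cl2, 40 °C
Reagents that add atoms: none
Why: The same olefin cross-metathesis as in step 1, with the aryl iodide and the free phenol inert towards the ruthenium carbene and the E alkene again favoured thermodynamically; no stereocentre is formed.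

Step 4
Reactants: 3 coniferyl 4-hydroxybenzoate; 6 5-iodoconiferyl 4-hydroxybenzoate
Product: 7 (Z)-3-(4-hydroxy-3-methoxyphenyl)-2-{2-hydroxy-5-[(E)-3-(4-hydroxybenzoyloxy)prop-1-en-1-yl]-3-methoxyphenyl}prop-2-en-1-yl 4-hydroxybenzoate
Conditions: Pd(OAc)2 (5 mol%), n-Bu4NCl (1 equiv), NaOAc (3 equiv), 3 (4 equiv, excess recovered), DMF, 85 °C, 6 added in portions
Reagents that add atoms: none
Why: Mizoroki–Heck reaction under Jeffery conditions, in which the carbon–iodine bond of 6 adds to zerovalent palladium, syn-carbopalladation of 3 puts the aryl group on C8 and palladium on the benzylic C7 stabilised by ring A, and syn β-hydride elimination of the single C8–H gives the trisubstituted stilbene with the two aryl groups trans (Z by the sequence rule), while the silver-free chloride-rich medium disfavours ester-chelated insertion and in-flask oxa-cyclisation, the acetate buffer keeps the phenols protonated, and the fourfold excess of 3 outcompetes the like alkenes of 6 and 7; no stereocentre is formed and either alkene geometry serves step 5.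

Step 5
Reactants: 7 the (Z)-2-hydroxystilbene bis(4-hydroxybenzoate)
Product: 9 quiquesetinerviusin A [(2S,3R)-2-(4-hydroxy-3-methoxyphenyl)-5-{(E)-3-[(4-hydroxybenzoyl)oxy]prop-1-en-1-yl}-7-methoxy-2,3-dihydro-1-benzofuran-3-yl]methyl 4-hydroxybenzoate, via p-quinone methide 8 (not isolated)
Conditions: TRIP [3,3'-bis(2,4,6-triisopropylphenyl)-1,1'-binaphthyl-2,2'-diyl hydrogen phosphate] (10 mol%, used as whichever enantiomer delivers 9), 4 Å MS, CH2Cl2 (0.01 M), −30 °C
Reagents that add atoms: none
Why: Proposed new method: an enantioselective intramolecular hydroaryloxylation (5-exo oxa-1,6-addition) in which the chiral phosphoric acid protonates C8 of the 4-hydroxystilbene unit to give p-quinone methide 8, whose C8 epimers interconvert through 7, and then, hydrogen-bonded to the quinone methide carbonyl and to the ring B phenol, lets only the (8R) epimer close by attack of the phenol oxygen on one face of C7, so that the carbon–oxygen bond formation fixes C2 (S) directly and C3 (R) by dynamic kinetic resolution with the aryl and acyloxymethyl groups trans to avoid eclipsing in the closing ring; the closest known reaction types are chiral phosphoric acid catalysed 1,6-additions to p-quinone methides (including those generated from hydroxystyrenes by protonation) and the achiral acid cyclisation of 2-hydroxystilbenes to trans-2-aryl-2,3-dihydrobenzofurans.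

## Compound list

1 | 2-methoxy-4-vinylphenol | COc1cc(C=C)ccc1O | starting material
2 | allyl 4-hydroxybenzoate (prop-2-en-1-yl 4-hydroxybenzoate) | C=CCOC(=O)c1ccc(O)cc1 | starting material
3 | (E)-3-(4-hydroxy-3-methoxyphenyl)prop-2-en-1-yl 4-hydroxybenzoate | COc1cc(/C=C/COC(=O)c2ccc(O)cc2)ccc1O | intermediate
4 | 5-iodovanillin (4-hydroxy-3-iodo-5-methoxybenzaldehyde) | COc1cc(C=O)cc(I)c1O | starting material
5 | 2-iodo-6-methoxy-4-vinylphenol | COc1cc(C=C)cc(I)c1O | intermediate
6 | (E)-3-(4-hydroxy-3-iodo-5-methoxyphenyl)prop-2-en-1-yl 4-hydroxybenzoate | COc1cc(/C=C/COC(=O)c2ccc(O)cc2)cc(I)c1O | intermediate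
7 | (Z)-3-(4-hydroxy-3-methoxyphenyl)-2-{2-hydroxy-5-[(E)-3-(4-hydroxybenzoyloxy)prop-1-en-1-yl]-3-methoxyphenyl}prop-2-en-1-yl 4-hydroxybenzoate | COc1cc(/C=C(\COC(=O)c2ccc(O)cc2)c2cc(/C=C/COC(=O)c3ccc(O)cc3)cc(OC)c2O)ccc1O | intermediate
8 | (E)-3-{4-hydroxy-3-[(2R)-1-(4-hydroxybenzoyloxy)-3-(3-methoxy-4-oxocyclohexa-2,5-dien-1-ylidene)propan-2-yl]-5-methoxyphenyl}prop-2-en-1-yl 4-hydroxybenzoate (p-quinone methide, reacting C8 epimer shown, exocyclic alkene geometry not fixed) | COC1=CC(=C[C@@H](COC(=O)c2ccc(O)cc2)c2cc(/C=C/COC(=O)c3ccc(O)cc3)cc(OC)c2O)C=CC1=O | intermediate (not isolated)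
9 | quiquesetinerviusin A, [(2S,3R)-2-(4-hydroxy-3-methoxyphenyl)-5-{(E)-3-[(4-hydroxybenzoyl)oxy]prop-1-en-1-yl}-7-methoxy-2,3-dihydro-1-benzofuran-3-yl]methyl 4-hydroxybenzoate | COc1cc([C@H]2Oc3c(OC)cc(/C=C/COC(=O)c4ccc(O)cc4)cc3[C@@H]2COC(=O)c2ccc(O)cc2)ccc1O | target

## Step count and risk

Total steps: 5. Longest linear sequence: 4 steps (4 → 5 → 6 → 7 → 9).

The three steps most likely to fail:

**Step 5 (the new cyclisation).** Three things can go wrong.
- Protonation may occur at C7 instead, giving the o-quinone methide of ring B. This is unproductive but reversible.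
- The side-chain hydroxystyrene of ring B may also be protonated and trapped intermolecularly, which is why the reaction is run dilute and cold.
- The enantioselectivity rests on 8 reverting to 7 faster than the mismatched epimer closes. If it does not, face-selective proton transfer becomes the selecting event and the ee may be low.

The fallback sets out from 7 and comes back at 9. Compound 7 is cyclised with an achiral acid (diphenyl phosphate, 10 mol%, CH2Cl2, 0 °C), the known acid closure of 2-hydroxystilbenes to trans-2-aryl-2,3-dihydrobenzofurans. This gives the racemate, that is 9 together with its mirror image, the (2R,3S)-enantiomer of 9 F1. The two are separated by preparative HPLC on an amylose tris(3,5-dimethylphenylcarbamate) phase to give 9.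

**Step 4 (Heck union).** The alkenes of 6 and of product 7 are of the same kind as that of 3, so selectivity is only statistical. Insertion could also go with the opposite regiochemistry, or the benzylic palladium intermediate could close to racemic 9 in the flask.

The fallback sets out from 3 (coupled with 4) and comes back at 7. It makes the union before the ring B side chain exists, so the aryl iodide carries no alkene.
- Heck coupling of 3 with 5-iodovanillin 4 under the same Pd(OAc)2/n-Bu4NCl/NaOAc conditions, near-stoichiometric, gives the aldehyde (Z)-2-(5-formyl-2-hydroxy-3-methoxyphenyl)-3-(4-hydroxy-3-methoxyphenyl)prop-2-en-1-yl 4-hydroxybenzoate F2.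
- Wittig methylenation (Ph3PCH3Br/KOtBu in excess, THF, −40 to 0 °C, kept short because the phenoxide can eject the allylic ester) gives the vinyl compound (Z)-2-(5-ethenyl-2-hydroxy-3-methoxyphenyl)-3-(4-hydroxy-3-methoxyphenyl)prop-2-en-1-yl 4-hydroxybenzoate F3.
- Cross-metathesis of F3 with 2, using the catalyst of step 1, gives 7. The trisubstituted stilbene alkene is inert to the ruthenium carbene.

**Step 3 (cross-metathesis on the iodinated vinylphenol).** The vinylphenol may homodimerise or polymerise, and the phenol may slow the catalyst.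

The fallback sets out from 4 and comes back at 6, bypassing 5. It builds the arm by classical homologation.
- 4 with (triphenylphosphoranylidene)acetaldehyde (toluene, 80 °C, no added base) gives (E)-3-(4-hydroxy-3-iodo-5-methoxyphenyl)prop-2-enal F4.
- Luche reduction (NaBH4, CeCl3·7H2O, MeOH, 0 °C) gives (E)-4-(3-hydroxyprop-1-en-1-yl)-2-iodo-6-methoxyphenol F5.
- Mitsunobu esterification of F5 with 4-hydroxybenzoic acid (PPh3, DIAD, THF, 0 °C) gives 6. The carboxylic acid reacts in preference to the phenols.

## Further compounds

F1 | step 5 | (2R,3S)-enantiomer of 9, [(2R,3S)-2-(4-hydroxy-3-methoxyphenyl)-5-{(E)-3-[(4-hydroxybenzoyl)oxy]prop-1-en-1-yl}-7-methoxy-2,3-dihydro-1-benzofuran-3-yl]methyl 4-hydroxybenzoate | COc1cc([C@@H]2Oc3c(OC)cc(/C=C/COC(=O)c4ccc(O)cc4)cc3[C@H]2COC(=O)c2ccc(O)cc2)ccc1O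
F2 | step 4 | (Z)-2-(5-formyl-2-hydroxy-3-methoxyphenyl)-3-(4-hydroxy-3-methoxyphenyl)prop-2-en-1-yl 4-hydroxybenzoate | COc1cc(/C=C(\COC(=O)c2ccc(O)cc2)c2cc(C=O)cc(OC)c2O)ccc1O
F3 | step 4 | (Z)-2-(5-ethenyl-2-hydroxy-3-methoxyphenyl)-3-(4-hydroxy-3-methoxyphenyl)prop-2-en-1-yl 4-hydroxybenzoate | COc1cc(/C=C(\COC(=O)c2ccc(O)cc2)c2cc(C=C)cc(OC)c2O)ccc1O
F4 | step 3 | (E)-3-(4-hydroxy-3-iodo-5-methoxyphenyl)prop-2-enal | COc1cc(/C=C/C=O)cc(I)c1O
F5 | step 3 | (E)-4-(3-hydroxyprop-1-en-1-yl)-2-iodo-6-methoxyphenol | COc1cc(/C=C/CO)cc(I)c1O
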